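**Plan**

- Retrosynthesis: the five benzyl ethers come off last; the O1–C7a bond of the dihydrofuran ring is cut to an aryl chloride and a C2 alcohol; C2–O1 goes back to C2–B; then the C2–ring B and C3–ring C bonds are cut together.
- Enabling feature: C2 and C3 are adjacent stereocentres that each carry one aryl group (ring B, the 4-hydroxyphenyl, on C2; ring C, the 3,5-dihydroxyphenyl, on C3). C2 also carries O1, which can stand in for boron, so both aryl groups can be added across the C2=C3 bond of an E-alkenyl boronate on ring A (the benzo ring).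
- Ring A is traced to 4-(benzyloxy)-2-bromo-6-chlorobenzaldehyde: CHO becomes C3=C2–B (boron–Wittig), C–Br takes the phenethyl arm at C4 (ring D), and C–Cl is kept for O1–C7a.
- Forward: ring A aldehyde, arm at C4, alkenyl boronate, three-component coupling that joins rings B and C (no ring formed), C–B oxidation, the only ring closure (O1–C7a, Pd-catalysed etherification), hydrogenolysis.
- Stereochemistry: anti addition across the E alkene sets the C2/C3 relative configuration, which becomes cis because oxidation and etherification both retain C2; the chiral bisphosphine on palladium sets the absolute configuration (2S,3R).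

Key step: step 9

Assumption: the (Rp,Rp) antipode of the MandyPhos ligand is taken to select the alkene face that leads to the (1S,2R) boronate; because the addition is stereospecifically anti, an opposite sense of induction would only call for the (Sp,Sp) ligand.

**Route**

Step 1
Reactants: 1 3-bromo-5-chlorophenol
Product: 2 1-(benzyloxy)-3-bromo-5-chlorobenzene
Conditions: BnBr, K2CO3, DMF, rt
Reagents that add atoms: benzyl bromide, BrCc1ccccc1
Why: Williamson ether synthesis, in which the phenoxide is the only nucleophile and both aryl halides are inert.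

Step 2
Reactants: 2 1-(benzyloxy)-3-bromo-5-chlorobenzene
Product: 3 4-(benzyloxy)-2-bromo-6-chlorobenzaldehyde
Conditions: LiN(iPr)2, THF, −78 °C; DMF, −78 °C → rt; H2O
Reagents that add atoms: N,N-dimethylformamide, CN(C)C=O
Why: Deprotonative lithiation and formylation, in which the hydrogen flanked by bromine and chlorine is the most acidic on the ring, the amide base at −78 °C should remove it without halogen–lithium exchange or aryne formation, and DMF traps the aryllithium.

Step 3
Reactants: 3 4-(benzyloxy)-2-bromo-6-chlorobenzaldehyde, 4 1-(benzyloxy)-4-vinylbenzene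
Product: 6 4-(benzyloxy)-2-chloro-6-[2-(4-benzyloxyphenyl)ethyl]benzaldehyde, via B-alkyl-9-BBN borane 5 (not isolated)
Conditions: 4, 9-BBN-H (slight deficit), THF, 0 °C → rt; then 3, Pd(dppf)Cl2 (3 mol%), aq. K3PO4, THF/DMF, 50 °C
Reagents that add atoms: none
Why: Anti-Markovnikov hydroboration followed by B-alkyl Suzuki–Miyaura coupling, in which the dppf–palladium catalyst should insert into C–Br far faster than into C–Cl and the aldehyde tolerates a primary alkylborane free of B–H and aqueous phosphate.

Step 4
Reactants: 6 4-(benzyloxy)-2-chloro-6-[2-(4-benzyloxyphenyl)ethyl]benzaldehyde, 7 bis(4,4,5,5-tetramethyl-1,3,2-dioxaborolan-2-yl)methane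
Product: 8 (E)-2-{2-[4-(benzyloxy)-2-chloro-6-(4-benzyloxyphenethyl)phenyl]vinyl}-4,4,5,5-tetramethyl-1,3,2-dioxaborolane
Conditions: 7, lithium 2,2,6,6-tetramethylpiperidide, THF, 0 °C; then 6, −78 °C → rt; H2O
Reagents that add atoms: none
Why: Boron–Wittig olefination, in which the lithiated geminal diboronate adds to the aldehyde and the β-boryl alkoxide loses a boron–oxygen unit, the E alkene being expected because the remaining boryl group turns away from the doubly ortho-substituted ring.

Step 5
Reactants: 8 (E)-alkenyl pinacol boronate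
Product: 9 (E)-{2-[4-(benzyloxy)-2-chloro-6-(4-benzyloxyphenethyl)phenyl]vinyl}boronic acid
Conditions: NaIO4, NH4OAc, acetone/H2O, rt
Reagents that add atoms: water, O
Why: Oxidative deprotection of a pinacol boronate, in which periodate cleaves the pinacol released in the hydrolysis equilibrium and so drives the ester to the boronic acid while alkene, chloride and benzyl ethers stay untouched.

Step 6
Reactants: 10 acenaphthoquinone
Product: 11 cis-1,2-dimethyl-1,2-dihydroacenaphthylene-1,2-diol (meso)
Conditions: AlMe3 (excess), toluene, 0 °C → rt; aq. HCl; recrystallisation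
Reagents that add atoms: trimethylaluminium, C[Al](C)C
Why: Double 1,2-addition of methylaluminium to the 1,2-diketone, in which the second methyl group should enter anti to the aluminium alkoxide left by the first and so place both hydroxyl groups on one face, the only arrangement that can later bridge boron.

Step 7
Reactants: 9 (E)-alkenylboronic acid, 11 cis-1,2-dimethyl-1,2-dihydroacenaphthylene-1,2-diol
Product: 12 (E)-alkenyl boronate of diol 11: cyclic ester of 9 with 11
Conditions: MgSO4, CH2Cl2, rt
Reagents that add atoms: none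
Why: Boronic ester condensation driven by dehydration, which puts the bulky rigid diol on boron because β-substituted alkenyl pinacol boronates tend to undergo direct Suzuki coupling where this hindered ester favours metallate shift.

Step 8
Reactants: 13 3,5-bis(benzyloxy)phenol
Product: 14 3,5-bis(benzyloxy)phenyl trifluoromethanesulfonate
Conditions: Tf2O, pyridine, CH2Cl2, 0 °C
Reagents that add atoms: trifluoromethanesulfonic anhydride, O=S(=O)(OS(=O)(=O)C(F)(F)F)C(F)(F)F
Why: O-sulfonylation of a phenol, which turns ring C into a halide-free electrophile for palladium.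

Step 9
Reactants: 12 (E)-alkenyl boronate of diol 11, 14 3,5-bis(benzyloxy)phenyl trifluoromethanesulfonate, 15 1-(benzyloxy)-4-bromobenzene
Product: 18 ester of diol 11 with (1S,2R)-2-[4-(benzyloxy)-2-chloro-6-(4-benzyloxyphenethyl)phenyl]-1-(4-benzyloxyphenyl)-2-[3,5-bis(benzyloxy)phenyl]ethylboronic acid, via 4-benzyloxyphenyllithium 16 (not isolated), via lithium boronate complex 17 (not isolated)
Conditions: 15, t-BuLi (2 equiv), Et2O, −78 °C; 12, THF, −78 → 0 °C; solvent switch to THF; KOTf, 14, Pd(OAc)2 (3 mol%), (Rp,Rp)-1,1'-bis(diphenylphosphino)-2,2'-bis[(S)-α-(dimethylamino)benzyl]ferrocene (MandyPhos, 3.6 mol%), THF, 60 °C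
Reagents that add atoms: none
Why: Aryllithium 16, made by bromine–lithium exchange, adds to the boron of 12 to give ate complex 17; Pd(OAc)2 is reduced in situ to zerovalent palladium, which inserts into the C–O bond of triflate 14, and the cationic arylpalladium binds the alkene of 17 and triggers a 1,2-shift of the 4-benzyloxyphenyl group from boron to C2 on the face opposite palladium, after which C3–Pd reductively eliminates with retention to form the C3–ring C bond. The closest known reaction type is the palladium-catalysed conjunctive cross-coupling of β-substituted alkenylboron ate complexes with aryl triflates, and no ring closes. The relative configuration at C2 and C3 follows from the stereospecific anti addition across the E alkene, and the absolute configuration from the alkene face that the MandyPhos-bound palladium selects. The step needs the metallate shift to beat direct Suzuki transfer of the alkenyl group, which the bulky diol 11 on boron is there to secure, and it needs the triflate to react in preference to the ring A chloride, which a diarylphosphine catalyst at 60 °C should leave alone. KOTf takes up the bromide from the exchange, which would otherwise occupy the cationic palladium.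

Step 10
Reactants: 18 (1S,2R)-boronate of diol 11
Product: 19 (1S,2R)-2-[4-(benzyloxy)-2-chloro-6-(4-benzyloxyphenethyl)phenyl]-1-(4-benzyloxyphenyl)-2-[3,5-bis(benzyloxy)phenyl]ethanol
Conditions: H2O2 (30% aq.), NaOH (3 M aq.), THF, 0 °C → rt
Reagents that add atoms: hydrogen peroxide, OO
Why: Oxidation of a C–B bond, in which hydroperoxide adds to boron and C2 migrates from boron to oxygen with retention, so the C2 configuration is carried over unchanged.

Step 11
Reactants: 19 (1S,2R)-chloro alcohol
Product: 20 (2S,3R)-6-(benzyloxy)-2-(4-benzyloxyphenyl)-3-[3,5-bis(benzyloxy)phenyl]-4-(4-benzyloxyphenethyl)-2,3-dihydrobenzofuran (cis)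
Conditions: Pd(OAc)2 (5 mol%), 2-(di-tert-butylphosphino)-1,1'-binaphthyl (6 mol%), Cs2CO3, toluene, 80 °C
Reagents that add atoms: none
Why: Intramolecular Buchwald-type C–O coupling, in which zerovalent palladium inserts into the aryl chloride and the divalent arylpalladium alkoxide reductively eliminates O1–C7a under a bulky dialkylbiarylphosphine that disfavours β-hydride elimination; the C2–O bond is never broken, so C2 is retained and the two aryl groups end up cis.

Step 12
Reactants: 20 (2S,3R)-pentabenzyl ether
Product: 21 (2S,3R)-3-(3,5-dihydroxyphenyl)-2-(4-hydroxyphenyl)-4-[2-(4-hydroxyphenyl)ethyl]-2,3-dihydro-1-benzofuran-6-ol (cis; CNP0174555.1)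
Conditions: H2 (1 atm), 10% Pd/C, EtOAc/MeOH, rt
Reagents that add atoms: none
Why: Hydrogenolysis of five aryl benzyl ethers under neutral conditions, which should spare the cyclic C2–O1 benzylic aryl ether as it does in 2-arylchromans and avoids the acid that would epimerise the cis ring to trans.

**Compound list**

1 | 3-bromo-5-chlorophenol | Oc1cc(Cl)cc(Br)c1 | starting material
2 | 1-(benzyloxy)-3-bromo-5-chlorobenzene | Clc1cc(Br)cc(OCc2ccccc2)c1 | intermediate
3 | 4-(benzyloxy)-2-bromo-6-chlorobenzaldehyde | O=Cc1c(Cl)cc(OCc2ccccc2)cc1Br | intermediate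
4 | 1-(benzyloxy)-4-vinylbenzene | C=Cc1ccc(OCc2ccccc2)cc1 | starting material
5 | 9-[2-(4-benzyloxyphenyl)ethyl]-9-borabicyclo[3.3.1]nonane | C1CC2CCCC(C1)B2CCc1ccc(OCc2ccccc2)cc1 | intermediate
6 | 4-(benzyloxy)-2-chloro-6-[2-(4-benzyloxyphenyl)ethyl]benzaldehyde | O=Cc1c(Cl)cc(OCc2ccccc2)cc1CCc1ccc(OCc2ccccc2)cc1 | intermediate
7 | bis(4,4,5,5-tetramethyl-1,3,2-dioxaborolan-2-yl)methane | CC1(C)OB(CB2OC(C)(C)C(C)(C)O2)OC1(C)C | starting material
8 | (E)-2-{2-[4-(benzyloxy)-2-chloro-6-(4-benzyloxyphenethyl)phenyl]vinyl}-4,4,5,5-tetramethyl-1,3,2-dioxaborolane | CC1(C)OB(/C=C/c2c(Cl)cc(OCc3ccccc3)cc2CCc2ccc(OCc3ccccc3)cc2)OC1(C)C | intermediate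
9 | (E)-{2-[4-(benzyloxy)-2-chloro-6-(4-benzyloxyphenethyl)phenyl]vinyl}boronic acid | OB(O)/C=C/c1c(Cl)cc(OCc2ccccc2)cc1CCc1ccc(OCc2ccccc2)cc1 | intermediate
10 | acenaphthoquinone | O=C1C(=O)c2cccc3cccc1c23 | starting material
11 | cis-1,2-dimethyl-1,2-dihydroacenaphthylene-1,2-diol (meso) | C[C@]1(O)c2cccc3cccc(c23)[C@@]1(C)O | intermediate
12 | cyclic ester of boronic acid 9 with diol 11 (E-alkenyl boronate) | Clc1cc(OCc2ccccc2)cc(CCc2ccc(OCc3ccccc3)cc2)c1/C=C/B1O[C@@]2(C)c3cccc4cccc(c34)[C@@]2(C)O1 | intermediate
13 | 3,5-bis(benzyloxy)phenol | Oc1cc(OCc2ccccc2)cc(OCc2ccccc2)c1 | starting material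
14 | 3,5-bis(benzyloxy)phenyl trifluoromethanesulfonate | O=S(=O)(Oc1cc(OCc2ccccc2)cc(OCc2ccccc2)c1)C(F)(F)F | intermediate
15 | 1-(benzyloxy)-4-bromobenzene | Brc1ccc(OCc2ccccc2)cc1 | starting material
16 | 4-benzyloxyphenyllithium | [Li]c1ccc(OCc2ccccc2)cc1 | intermediate
17 | lithium (E)-alkenyl(4-benzyloxyphenyl)boronate complex of diol 11 (configuration at boron left open) | [Li+].Clc1cc(OCc2ccccc2)cc(CCc2ccc(OCc3ccccc3)cc2)c1/C=C/[B-]1(c2ccc(OCc3ccccc3)cc2)O[C@@]2(C)c3cccc4cccc(c34)[C@@]2(C)O1 | intermediate
18 | ester of diol 11 with (1S,2R)-2-[4-(benzyloxy)-2-chloro-6-(4-benzyloxyphenethyl)phenyl]-1-(4-benzyloxyphenyl)-2-[3,5-bis(benzyloxy)phenyl]ethylboronic acid | Clc1cc(OCc2ccccc2)cc(CCc2ccc(OCc3ccccc3)cc2)c1[C@@H](c1cc(OCc2ccccc2)cc(OCc2ccccc2)c1)[C@@H](c1ccc(OCc2ccccc2)cc1)B1O[C@@]2(C)c3cccc4cccc(c34)[C@@]2(C)O1 | intermediate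
19 | (1S,2R)-2-[4-(benzyloxy)-2-chloro-6-(4-benzyloxyphenethyl)phenyl]-1-(4-benzyloxyphenyl)-2-[3,5-bis(benzyloxy)phenyl]ethanol | Clc1cc(OCc2ccccc2)cc(CCc2ccc(OCc3ccccc3)cc2)c1[C@@H](c1cc(OCc2ccccc2)cc(OCc2ccccc2)c1)[C@@H](c1ccc(OCc2ccccc2)cc1)O | intermediate
20 | (2S,3R)-6-(benzyloxy)-2-(4-benzyloxyphenyl)-3-[3,5-bis(benzyloxy)phenyl]-4-(4-benzyloxyphenethyl)-2,3-dihydrobenzofuran (cis) | c1ccccc1COc1ccc(CCc2cc(OCc4ccccc4)cc3c2[C@@H](c2cc(OCc4ccccc4)cc(OCc4ccccc4)c2)[C@@H](c2ccc(OCc4ccccc4)cc2)O3)cc1 | intermediate
21 | (2S,3R)-3-(3,5-dihydroxyphenyl)-2-(4-hydroxyphenyl)-4-[2-(4-hydroxyphenyl)ethyl]-2,3-dihydro-1-benzofuran-6-ol (cis) | Oc1ccc(CCc2cc(O)cc3c2[C@@H](c2cc(O)cc(O)c2)[C@@H](c2ccc(O)cc2)O3)cc1 | target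

**Step count**

Total: 12 steps. Longest linear sequence: 10 steps (steps 1, 2, 3, 4, 5, 7, 9, 10, 11, 12); steps 6 and 8 are side branches.

**Steps most likely to fail**

Step 9. The alkene of 17 sits next to a ring with two ortho substituents, so binding to the arylpalladium cation may be slow. Transfer of the alkenyl group to palladium (direct Suzuki coupling) could then overtake the metallate shift, or the ligand could distinguish the two alkene faces poorly. The fallback gives up the metallate route and forms the C2–C3 bond by carbene C–H insertion; it sets out from aldehyde 6 and comes back at 20, so steps 10 and 11 are not needed. 3,5-Bis(benzyloxy)phenylmagnesium bromide F1, made from purchased 1-bromo-3,5-bis(benzyloxy)benzene and magnesium in THF, would add to 6 to give racemic [4-(benzyloxy)-2-chloro-6-(4-benzyloxyphenethyl)phenyl][3,5-bis(benzyloxy)phenyl]methanol F2. MnO2 in CH2Cl2 would oxidise it to the corresponding benzophenone F3. The chloride ortho to the ketone would then be coupled with purchased 4-(benzyloxy)benzyl alcohol (Pd2(dba)3, tBuBrettPhos, Cs2CO3, toluene, 90 °C) to give the aryl 4-benzyloxybenzyl ether ketone F4. Hydrazine hydrate with catalytic AcOH in hot n-butanol would give the hydrazone F5. MnO2 at 0 °C would oxidise this to the diaryldiazomethane F6, which is filtered and treated with Rh2(R-PTAD)4 (or its antipode, whichever delivers the 2S,3R product). The donor/donor rhodium carbene should insert into the O–CH2 bond of the ortho benzyl ether, a reaction type known to give cis-2,3-diaryl-2,3-dihydrobenzofurans enantioselectively, and so deliver 20. The selectivity to watch there is insertion into the ether C–H in preference to the benzylic C–H of the phenethyl arm.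

Step 11. The palladium alkoxide may undergo β-hydride elimination, which oxidises the alcohol to the ketone and reduces the chloride, or insertion into the hindered, electron-rich chloride may be too slow. The fallback moves the C–O bond formation to copper, where no palladium alkoxide is involved; it sets out from 19 and comes back at 20. Miyaura borylation of the chloride (Pd2(dba)3, XPhos, B2pin2, KOAc, dioxane, 100 °C) would give the aryl pinacol boronate of the (1S,2R) alcohol F7. Intramolecular Chan–Lam etherification (Cu(OAc)2, pyridine, 4 Å molecular sieves, air, CH2Cl2, rt) would then close O1–C7a with the C2–O bond untouched, giving 20.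

Step 2. Lithiation may occur next to the benzyloxy group instead of between the halogens, a halogen may migrate, or lithium halide may be lost to an aryne; each path gives regioisomeric or halogen-scrambled aldehydes. The fallback avoids the metalation by using a ring that already carries the oxygen and two equivalent halogens; it sets out from 4 (through borane 5) and comes back at 6, replacing steps 1 to 3. Purchased 2,6-dichloro-4-hydroxybenzaldehyde would be benzylated (BnBr, K2CO3, DMF) to 4-(benzyloxy)-2,6-dichlorobenzaldehyde F8. F8, used in excess and recovered, would be coupled once with borane 5 under B-alkyl Suzuki conditions for aryl chlorides (Pd(OAc)2, SPhos, aq. K3PO4, THF, 60 °C). Because the two chlorides are equivalent, only mono- against double coupling has to be controlled, and the mono-coupled product is 6.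

**Further compounds**

F1 | step 9 | 3,5-bis(benzyloxy)phenylmagnesium bromide | Br[Mg]c1cc(OCc2ccccc2)cc(OCc2ccccc2)c1
F2 | step 9 | [4-(benzyloxy)-2-chloro-6-(4-benzyloxyphenethyl)phenyl][3,5-bis(benzyloxy)phenyl]methanol (racemic) | OC(c1cc(OCc2ccccc2)cc(OCc2ccccc2)c1)c1c(Cl)cc(OCc2ccccc2)cc1CCc1ccc(OCc2ccccc2)cc1
F3 | step 9 | [4-(benzyloxy)-2-chloro-6-(4-benzyloxyphenethyl)phenyl][3,5-bis(benzyloxy)phenyl]methanone | O=C(c1cc(OCc2ccccc2)cc(OCc2ccccc2)c1)c1c(Cl)cc(OCc2ccccc2)cc1CCc1ccc(OCc2ccccc2)cc1
F4 | step 9 | {4-(benzyloxy)-2-[(4-benzyloxybenzyl)oxy]-6-(4-benzyloxyphenethyl)phenyl}[3,5-bis(benzyloxy)phenyl]methanone | O=C(c1cc(OCc2ccccc2)cc(OCc2ccccc2)c1)c1c(OCc2ccc(OCc3ccccc3)cc2)cc(OCc2ccccc2)cc1CCc1ccc(OCc2ccccc2)cc1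
F5 | step 9 | hydrazone of ketone F4 | NN=C(c1cc(OCc2ccccc2)cc(OCc2ccccc2)c1)c1c(OCc2ccc(OCc3ccccc3)cc2)cc(OCc2ccccc2)cc1CCc1ccc(OCc2ccccc2)cc1
F6 | step 9 | diaryldiazomethane from hydrazone F5 | [N-]=[N+]=C(c1cc(OCc2ccccc2)cc(OCc2ccccc2)c1)c1c(OCc2ccc(OCc3ccccc3)cc2)cc(OCc2ccccc2)cc1CCc1ccc(OCc2ccccc2)cc1
F7 | step 11 | (1S,2R)-2-[4-(benzyloxy)-2-(4,4,5,5-tetramethyl-1,3,2-dioxaborolan-2-yl)-6-(4-benzyloxyphenethyl)phenyl]-1-(4-benzyloxyphenyl)-2-[3,5-bis(benzyloxy)phenyl]ethanol | CC1(C)OB(c2cc(OCc3ccccc3)cc(CCc3ccc(OCc4ccccc4)cc3)c2[C@@H](c2cc(OCc3ccccc3)cc(OCc3ccccc3)c2)[C@@H](c2ccc(OCc3ccccc3)cc2)O)OC1(C)C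
F8 | step 2 | 4-(benzyloxy)-2,6-dichlorobenzaldehyde | O=Cc1c(Cl)cc(OCc2ccccc2)cc1Cl
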